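**Retrosynthetic overview**
1. Target 31 is cut at C8–C9 (ring B) and at C11–C12 in one operation. The enabling feature is that ring B carries its exocyclic methylene on C8, directly beside C9, and C9's only other branch is the C11H2–C12H2 tether to the butenolide α-carbon C13. This maps onto a C8 vinyl radical (from 2-iodoalkene 23), a C9=C11 vinyl group on quaternary C10, and the 4-acetoxy-α-methylene lactone 29.
2. 23 comes from alkyne 21. Its C19 ester and C20 acetoxymethyl are released from the temporary bridged C19–O–C20 lactone 18. Vinyl (C10) and methyl (C4) enter by two enolate alkylations trans to the C5 chain of hemiester 12.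
3. 12 comes from catalytic desymmetrisation of meso anhydride 11 (this fixes C5, the only catalyst-controlled centre). 11 comes from tetraester 8, assembled from pent-4-ynal, two dimethyl malonates and 1,3-dibromopropane.
4. Ring order: ring A (step 3), temporary anhydride ring (step 5), temporary lactone ring (step 10), butenolide ring of 29 (step 15), ring B last (step 17).

Key step: step 17

Assumption: labdane numbering (C1–C20) is used for all intermediates, and the pseudo-enantiomer of the cinchona catalyst is chosen to esterify the carbonyl that becomes C20 as drawn.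

**Route**

Step 1
Reactants: 1 pent-4-yn-1-ol
Product: 2 pent-4-ynal
Conditions: TEMPO (cat.), PhI(OAc)2, CH2Cl2, rt; used as a solution
Reagents that add atoms: none
Why: TEMPO-catalysed alcohol oxidation should stop at the aldehyde and leave the terminal alkyne untouched.

Step 2
Reactants: 2 pent-4-ynal; 3 dimethyl malonate (2.2 equiv)
Product: 5 tetramethyl 2-(but-3-yn-1-yl)propane-1,1,3,3-tetracarboxylate, via alkylidene malonate 4 (not isolated)
Conditions: piperidine (cat.), AcOH (cat.), toluene, rt to 60 °C; then NaOMe (cat.), MeOH, rt
Reagents that add atoms: none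
Why: Knoevenagel condensation followed by Michael addition of a second malonate to the doubly activated alkylidene malonate is the classical entry to alkylidene bis-malonates and places the future C5 between the future C4 and C10.

Step 3
Reactants: 5 tetramethyl 2-(but-3-yn-1-yl)propane-1,1,3,3-tetracarboxylate; 6 1,3-dibromopropane
Product: 8 tetramethyl 2-(but-3-yn-1-yl)cyclohexane-1,1,3,3-tetracarboxylate, via bromide 7 (not isolated)
Conditions: NaH (2.2 equiv), DMF, 0 °C; 6 (1.05 equiv), high dilution, 60 °C
Reagents that add atoms: none
Why: Double malonate alkylation (Perkin-type cycloalkane synthesis), intermolecular then 6-exo-tet, should close ring A with C1–C3 from the dibromide; malonate anions are too weakly basic to deprotonate the alkyne.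

Step 4
Reactants: 8 tetramethyl 2-(but-3-yn-1-yl)cyclohexane-1,1,3,3-tetracarboxylate
Product: 10 2-(but-3-yn-1-yl)cyclohexane-1,3-dicarboxylic acid (mixture of diastereomers), via tetraacid 9 (not isolated)
Conditions: KOH, MeOH/H2O, 80 °C; HCl; then neat, 170 °C
Reagents that add atoms: potassium hydroxide, [K+].[OH-]
Why: Saponification and thermal decarboxylation of the two malonic acid units should leave one carboxyl on each of C4 and C10; the stereochemical mixture is of no consequence because the next step converges.

Step 5
Reactants: 10 2-(but-3-yn-1-yl)cyclohexane-1,3-dicarboxylic acid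
Product: 11 meso all-cis 9-(but-3-yn-1-yl)-3-oxabicyclo[3.3.1]nonane-2,4-dione
Conditions: Ac2O, NaOAc (cat.), 140 °C; recrystallisation
Reagents that add atoms: none
Why: Cyclic anhydride formation under epimerising conditions (enolisation of open mixed anhydrides) should funnel the diacids into the bridged meso anhydride with the butynyl group equatorial on the carbocycle, and the minor meso isomer should be removable by crystallisation.

Step 6
Reactants: 11 meso all-cis 9-(but-3-yn-1-yl)-3-oxabicyclo[3.3.1]nonane-2,4-dione
Product: 12 all-cis 2-(but-3-yn-1-yl)-3-(methoxycarbonyl)cyclohexane-1-carboxylic acid (ester on the future C10, acid on the future C4)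
Conditions: hydroquinine or hydroquinidine anthraquinone-1,4-diyl diether, (DHQ)2AQN or (DHQD)2AQN (0.2 equiv; whichever leads to 12), MeOH (10 equiv), Et2O, −20 °C
Reagents that add atoms: methanol, CO
Why: Cinchona-alkaloid-catalysed desymmetrising alcoholysis of a meso cyclic anhydride should differentiate the enantiotopic carbonyls and thereby make C5 the single catalyst-set stereocentre, from which C4, C10 and C9 are later relayed.

Step 7
Reactants: 12 hemiester; 13 phenyl vinyl sulfoxide
Product: 14 2-(but-3-yn-1-yl)-3-(methoxycarbonyl)-3-[2-(phenylsulfinyl)ethyl]cyclohexane-1-carboxylic acid (mixture at sulfur)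
Conditions: LiN(iPr)2 (3.2 equiv), THF, −78 °C; 13 (1.3 equiv), −78 to −30 °C; aq. HCl
Reagents that add atoms: none
Why: At −78 °C only the ester α-position is enolised beside carboxylate and acetylide, and Michael addition to the vinyl sulfoxide (a vinyl cation equivalent) should occur on the face trans to the C5 chain and the C4 carboxylate, making C10 quaternary with its ester (future C20) cis to the chain.

Step 8
Reactants: 14 sulfoxide
Product: 15 2-(but-3-yn-1-yl)-3-(methoxycarbonyl)-3-vinylcyclohexane-1-carboxylic acid
Conditions: toluene, 110 °C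
Reagents that add atoms: none
Why: Thermal syn-elimination of the sulfoxide (Ei) can only use the hydrogens on the carbon next to C10 and should unveil the C9=C11 vinyl group.

Step 9
Reactants: 15 vinyl acid ester
Product: 16 2-(but-3-yn-1-yl)-3-(methoxycarbonyl)-1-methyl-3-vinylcyclohexane-1-carboxylic acid (both carboxyl carbons and butynyl on one face, methyl and vinyl on the other)
Conditions: LiN(iPr)2 (3.3 equiv), THF, 0 °C; MeI (1.2 equiv), −78 to −20 °C; aq. HCl
Reagents that add atoms: iodomethane, CI
Why: Alkylation of the carboxylic acid dianion (enediolate) should take methyl iodide on the face trans to the C5 chain and to the C10 ester, setting C4 with its carboxyl cis to C20; the lithium acetylide is not methylated in THF at low temperature and the quaternary ester has no α-hydrogen.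

Step 10
Reactants: 16 methylated acid ester
Product: 18 9-(but-3-yn-1-yl)-1-methyl-5-vinyl-3-oxabicyclo[3.3.1]nonan-2-one (C19–O–C20 lactone), via hydroxy acid 17 (not isolated)
Conditions: LiEt3BH (5 equiv), THF, 0 °C to rt; then 2 M HCl, rt
Reagents that add atoms: none
Why: LiEt3BH reduces the hindered ester but not the lithium carboxylate, and the 1,3-diaxial hydroxymethyl and carboxyl groups should lactonise on acidification, a temporary ring that also confirms the cis relation of C19 and C20.

Step 11
Reactants: 18 bridged lactone
Product: 20 methyl 2-(but-3-yn-1-yl)-3-(hydroxymethyl)-1-methyl-3-vinylcyclohexane-1-carboxylate, via potassium carboxylate 19 (not isolated)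
Conditions: KOH (1.5 equiv), MeOH/H2O, 60 °C; evaporate, CO2 to neutralise excess base; MeI, DMF, rt
Reagents that add atoms: potassium hydroxide, [K+].[OH-]; iodomethane, CI
Why: Saponification followed by O-alkylation of the carboxylate under non-alkoxide conditions should open the lactone irreversibly to the hydroxy methyl ester, which is used at once.

Step 12
Reactants: 20 hydroxy ester
Product: 21 methyl 3-(acetoxymethyl)-2-(but-3-yn-1-yl)-1-methyl-3-vinylcyclohexane-1-carboxylate
Conditions: Ac2O, pyridine, DMAP (cat.), CH2Cl2, 0 °C
Reagents that add atoms: acetic anhydride, CC(=O)OC(C)=O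
Why: Acetylation of the primary neopentyl alcohol should be faster than base-free relactonisation and fixes the C20 acetate of the target.

Step 13
Reactants: 21 alkyne acetate
Product: 23 methyl 3-(acetoxymethyl)-2-(3-iodobut-3-en-1-yl)-1-methyl-3-vinylcyclohexane-1-carboxylate, via alkenylborane 22 (not isolated)
Conditions: 9-iodo-9-BBN (1.2 equiv), pentane/CH2Cl2, −20 to 0 °C; then AcOH, 0 °C to rt
Reagents that add atoms: 9-iodo-9-borabicyclo[3.3.1]nonane, IB1C2CCCC1CCC2
Why: Haloboration of a terminal alkyne (iodine to the internal carbon) followed by protodeboronation is a Markovnikov hydroiodination that is selective for terminal alkynes over alkenes and should give the 2-iodo-1-alkene.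

Step 14
Reactants: 24 methyl acrylate; 25 (tert-butyldimethylsilyloxy)acetaldehyde
Product: 26 methyl 2-[2-(tert-butyldimethylsilyloxy)-1-hydroxyethyl]acrylate (racemic)
Conditions: DABCO (0.5 equiv), 24 (excess), MeOH, rt
Reagents that add atoms: none
Why: Morita–Baylis–Hillman reaction of an acrylate with an unhindered aldehyde.

Step 15
Reactants: 26 silyl ether
Product: 28 4-hydroxy-3-methylenedihydrofuran-2(3H)-one (racemic), via diol ester 27 (not isolated)
Conditions: 2 M HCl, THF, rt
Reagents that add atoms: none
Why: Acidic desilylation frees the primary alcohol, which should lactonise onto the methyl ester to the γ-lactone.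

Step 16
Reactants: 28 hydroxy lactone
Product: 29 3-methylene-2-oxotetrahydrofuran-4-yl acetate (racemic)
Conditions: Ac2O, pyridine, CH2Cl2, 0 °C
Reagents that add atoms: acetic anhydride, CC(=O)OC(C)=O
Why: Acetylation at low temperature without nucleophilic catalyst should avoid SN2' isomerisation of the allylic acetate; the racemate suffices because this stereocentre is destroyed in step 17.

Step 17
Reactants: 23 2-iodoalkene; 29 3-methylene-2-oxotetrahydrofuran-4-yl acetate (5 equiv)
Product: 31 CNP0104712.1, via acetoxy lactone 30 (not isolated)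
Conditions: Bu3SnH (1.3 equiv) and AIBN (0.2 equiv) by syringe pump, benzene (0.01 M in 23), 80 °C; then DBU, 0 °C
Reagents that add atoms: none
Why: Bu3Sn• abstracts iodine from 23 to give the σ-vinyl radical at C8, which closes ring B by 6-exo-trig attack on the internal vinyl carbon C9; the resulting primary C11 radical adds to the exocyclic methylene of 29 (Giese addition), the α-lactone radical is reduced by Bu3SnH to 30, and DBU then expels acetate by E1cB to unveil the C13=C14 butenolide. The closest known reaction types are the Stork vinyl-radical cyclisation run as a tandem cyclisation–intermolecular trapping, and radical additions to Morita–Baylis–Hillman acetates. Ring B closes in the 6-exo-trig mode through a chair transition state that is trans-fused to ring A, because both arms (C6–C7–C8 on C5, vinyl on C10) are equatorial while C19 and C20 stay axial. The new stereocentre C9 is set by substrate control: the vinyl group should react in the rotamer in which C9=C11 eclipses the smallest allylic substituent (the C10–C20 bond), so that C11 ends equatorial (β) and H9 axial, anti to C20. The step needs ring closure to outrun bimolecular capture or reduction of the vinyl radical, exo over endo attack, and capture of the C11 radical by 29 before reduction; these should be secured by the vicinal diequatorial arms next to quaternary C10, by slow addition of Bu3SnH at high dilution, and by the polarity match between the nucleophilic primary radical and the electron-poor acceptor used in excess.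

**Compound list**
1 | pent-4-yn-1-ol | C#CCCCO | starting material
2 | pent-4-ynal | C#CCCC=O | intermediate
3 | dimethyl malonate | COC(=O)CC(=O)OC | starting material
4 | dimethyl 2-(pent-4-yn-1-ylidene)malonate | C#CCCC=C(C(=O)OC)C(=O)OC | intermediate
5 | tetramethyl 2-(but-3-yn-1-yl)propane-1,1,3,3-tetracarboxylate | C#CCCC(C(C(=O)OC)C(=O)OC)C(C(=O)OC)C(=O)OC | intermediate
6 | 1,3-dibromopropane | BrCCCBr | starting material
7 | tetramethyl 6-bromo-2-(but-3-yn-1-yl)hexane-1,1,3,3-tetracarboxylate | C#CCCC(C(C(=O)OC)C(=O)OC)C(CCCBr)(C(=O)OC)C(=O)OC | intermediate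
8 | tetramethyl 2-(but-3-yn-1-yl)cyclohexane-1,1,3,3-tetracarboxylate | C#CCCC1C(C(=O)OC)(C(=O)OC)CCCC1(C(=O)OC)C(=O)OC | intermediate
9 | 2-(but-3-yn-1-yl)cyclohexane-1,1,3,3-tetracarboxylic acid | C#CCCC1C(C(=O)O)(C(=O)O)CCCC1(C(=O)O)C(=O)O | intermediate
10 | 2-(but-3-yn-1-yl)cyclohexane-1,3-dicarboxylic acid, mixture of diastereomers | C#CCCC1C(C(=O)O)CCCC1C(=O)O | intermediate
11 | meso 9-(but-3-yn-1-yl)-3-oxabicyclo[3.3.1]nonane-2,4-dione, butynyl cis to both carbonyl carbons | C#CCC[C@@H]1[C@H]2CCC[C@@H]1C(=O)OC2=O | intermediate
12 | all-cis 2-(but-3-yn-1-yl)-3-(methoxycarbonyl)cyclohexane-1-carboxylic acid, single enantiomer | C#CCC[C@@H]1[C@H](C(=O)OC)CCC[C@@H]1C(=O)O | intermediate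
13 | phenyl vinyl sulfoxide | C=CS(=O)c1ccccc1 | starting material
14 | 2-(but-3-yn-1-yl)-3-(methoxycarbonyl)-3-[2-(phenylsulfinyl)ethyl]cyclohexane-1-carboxylic acid; carboxyl, ester and butynyl cis, sulfinylethyl trans to butynyl, mixture at sulfur | C#CCC[C@@H]1[C@@](C(=O)OC)(CCS(=O)c2ccccc2)CCC[C@@H]1C(=O)O | intermediate
15 | 2-(but-3-yn-1-yl)-3-(methoxycarbonyl)-3-vinylcyclohexane-1-carboxylic acid; carboxyl, ester and butynyl cis, vinyl trans to butynyl | C#CCC[C@@H]1[C@@](C(=O)OC)(C=C)CCC[C@@H]1C(=O)O | intermediate
16 | 2-(but-3-yn-1-yl)-3-(methoxycarbonyl)-1-methyl-3-vinylcyclohexane-1-carboxylic acid; carboxyl, ester and butynyl on one face, methyl and vinyl on the other | C#CCC[C@@H]1[C@@](C(=O)OC)(C=C)CCC[C@]1(C)C(=O)O | intermediate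
17 | 2-(but-3-yn-1-yl)-3-(hydroxymethyl)-1-methyl-3-vinylcyclohexane-1-carboxylic acid, same relative configuration | C#CCC[C@@H]1[C@@](CO)(C=C)CCC[C@]1(C)C(=O)O | intermediate
18 | 9-(but-3-yn-1-yl)-1-methyl-5-vinyl-3-oxabicyclo[3.3.1]nonan-2-one, butynyl on the side of the lactone bridge | C#CCC[C@@H]1[C@@]2(C=C)CCC[C@]1(C)C(=O)OC2 | intermediate
19 | potassium 2-(but-3-yn-1-yl)-3-(hydroxymethyl)-1-methyl-3-vinylcyclohexane-1-carboxylate | C#CCC[C@@H]1[C@@](CO)(C=C)CCC[C@]1(C)C(=O)[O-].[K+] | intermediate
20 | methyl 2-(but-3-yn-1-yl)-3-(hydroxymethyl)-1-methyl-3-vinylcyclohexane-1-carboxylate; ester, butynyl and hydroxymethyl cis | C#CCC[C@@H]1[C@@](CO)(C=C)CCC[C@]1(C)C(=O)OC | intermediate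
21 | methyl 3-(acetoxymethyl)-2-(but-3-yn-1-yl)-1-methyl-3-vinylcyclohexane-1-carboxylate; ester, butynyl and acetoxymethyl cis | C#CCC[C@@H]1[C@@](COC(C)=O)(C=C)CCC[C@]1(C)C(=O)OC | intermediate
22 | (Z)-2-iodoalkenyl-9-BBN adduct of 21, boron on the terminal carbon, cis to iodine | I/C(CC[C@@H]1[C@@](COC(C)=O)(C=C)CCC[C@]1(C)C(=O)OC)=C\B1C2CCCC1CCC2 | intermediate
23 | methyl 3-(acetoxymethyl)-2-(3-iodobut-3-en-1-yl)-1-methyl-3-vinylcyclohexane-1-carboxylate; ester, iodobutenyl and acetoxymethyl cis | C=C(I)CC[C@@H]1[C@@](COC(C)=O)(C=C)CCC[C@]1(C)C(=O)OC | intermediate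
24 | methyl acrylate | C=CC(=O)OC | starting material
25 | (tert-butyldimethylsilyloxy)acetaldehyde | CC(C)(C)[Si](C)(C)OCC=O | starting material
26 | methyl 2-[2-(tert-butyldimethylsilyloxy)-1-hydroxyethyl]acrylate, racemic | C=C(C(=O)OC)C(O)CO[Si](C)(C)C(C)(C)C | intermediate
27 | methyl 3,4-dihydroxy-2-methylenebutanoate, racemic | C=C(C(=O)OC)C(O)CO | intermediate
28 | 4-hydroxy-3-methylenedihydrofuran-2(3H)-one, racemic | C=C1C(O)COC1=O | intermediate
29 | 3-methylene-2-oxotetrahydrofuran-4-yl acetate, racemic | C=C1C(OC(C)=O)COC1=O | intermediate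
30 | 14-acetoxy-13,14-dihydro derivative of 31, mixture at C13 and C14 | C=C1CC[C@@H]2[C@](COC(C)=O)(CCC[C@]2(C)C(=O)OC)[C@H]1CCC1C(OC(C)=O)COC1=O | intermediate
31 | CNP0104712.1, methyl 20-acetoxylabda-8(17),13-dien-16,15-olid-19-oate (5α-H, 9α-H, 10β-CH2OAc, 4β-CO2Me) | C=C1CC[C@@H]2[C@](COC(C)=O)(CCC[C@]2(C)C(=O)OC)[C@H]1CCC1=CCOC1=O | target

**Summary**
Total step count: 17. Longest linear sequence: 14 steps (steps 1–13 and 17); steps 14–16 form the side branch to 29.

Steps most likely to fail:

- Step 17. The vinyl radical may be captured by the acceptor or reduced before it cyclises, closure may go partly in the endo mode, or facial selectivity at C9 may erode. Fallback: setting out from 23, cross-metathesis of the C10 vinyl group with 3-allylfuran-2(5H)-one (second-generation Hoveyda–Grubbs catalyst, CH2Cl2, 40 °C) should attach the complete side chain first, giving the (E)-alkene methyl 3-(acetoxymethyl)-2-(3-iodobut-3-en-1-yl)-1-methyl-3-[(E)-3-(2-oxo-2,5-dihydrofuran-3-yl)prop-1-en-1-yl]cyclohexane-1-carboxylate F1. A purely intramolecular, reductive Stork vinyl-radical 6-exo cyclisation of F1 (Bu3SnH, AIBN, benzene, 80 °C, no external acceptor) then comes back to the route at 31.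

- Step 6. Discrimination of the enantiotopic carbonyls of the bridged glutaric-type anhydride may be insufficient. Fallback: setting out from 11, unselective methanolysis (MeOH, Et3N) should give the racemic hemiester F2. Classical resolution by crystallisation of the 1-phenylethylammonium salt of 12 F3 (using the amine enantiomer that crystallises with 12), followed by acidification, comes back to the route at 12.

- Step 7. Conjugate addition of the hindered enolate to the vinyl sulfoxide may be sluggish, or the enolate may be quenched by proton transfer. Fallback: setting out from 12, the same enolate is trapped with acetaldehyde (aldol addition, −78 °C) to give the β-hydroxy ester 2-(but-3-yn-1-yl)-3-(1-hydroxyethyl)-3-(methoxycarbonyl)cyclohexane-1-carboxylic acid F4. Mesylation (MsCl, Et3N) gives the mesylate of F4 F5, and E2 elimination towards the methyl group (DBU, toluene, 110 °C) comes back to the route at 15.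

**Further compounds**
F1 | step 17 | methyl 3-(acetoxymethyl)-2-(3-iodobut-3-en-1-yl)-1-methyl-3-[(E)-3-(2-oxo-2,5-dihydrofuran-3-yl)prop-1-en-1-yl]cyclohexane-1-carboxylate | C=C(I)CC[C@@H]1[C@@](COC(C)=O)(/C=C/CC2=CCOC2=O)CCC[C@]1(C)C(=O)OC
F2 | step 6 | racemic hemiester (12 together with its enantiomer) | C#CCC[C@@H]1[C@H](C(=O)OC)CCC[C@@H]1C(=O)O.C#CCC[C@H]1[C@@H](C(=O)OC)CCC[C@H]1C(=O)O
F3 | step 6 | 1-phenylethylammonium salt of 12 (one enantiomer of the amine, drawn without its configuration) | C#CCC[C@@H]1[C@H](C(=O)OC)CCC[C@@H]1C(=O)[O-].CC([NH3+])c1ccccc1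
F4 | step 7 | 2-(but-3-yn-1-yl)-3-(1-hydroxyethyl)-3-(methoxycarbonyl)cyclohexane-1-carboxylic acid, mixture at the carbinol carbon | C#CCC[C@@H]1[C@@](C(=O)OC)(C(C)O)CCC[C@@H]1C(=O)O
F5 | step 7 | mesylate of F4 | C#CCC[C@@H]1[C@@](C(=O)OC)(C(C)OS(C)(=O)=O)CCC[C@@H]1C(=O)O
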